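**The ceiling.** Your closed, stirred, isothermal vessel holds starting material, reagent, free catalyst and protic impurity, and two earlier runs differ from the flask in their reagent charge.

| setting | ochre | grey | flask |
|---|---|---|---|
| starting material | 0.020 M | 0.020 M | 0.020 M |
| reagent | 0.015 M | 0.022 M | 0.0300 M |
| protic impurity | 0.40 mM | 0.40 mM | 0.400 mM |
| free catalyst | 0.50 mM | 0.50 mM | 0.50 mM |
| remark | run made earlier | run made earlier |  |
| time |  |  | 10 d |

| run | time / d | starting material / % | product / % |
|---|---|---|---|
| ochre | 1.25 | 64.0 | 32.5 |
| ochre | 3.00 | 36.7 | 59.6 |
| ochre | 4.00 | 29.1 | 68.5 |
| ochre | 6.00 | 21.9 | 72.2 |
| ochre | 8.00 | 21.5 | 74.0 |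
| ochre | 10.0 | 21.0 | 74.2 |
| grey | 0.500 | 77.0 | 17.2 |
| grey | 1.67 | 43.1 | 54.0 |
| grey | 3.00 | 17.0 | 78.2 |
| grey | 4.00 | 8.0 | 90.9 |
| grey | 6.00 | 0.1 | 97.4 |
| grey | 8.00 | 0 | 99.6 |
| grey | 10.0 | 0 | 99.4 |

(standard deviation of a reading: 1 percentage point)

- the reaction counts as stopped when no species that holds the starting material changes by six tenths of a point or more over the second half of the time

* at 10 d, what has stopped the reaction, if anything has (all of the starting material has reacted / forward and back rates have come level / the reagent has run out first / no working catalyst is left / it is still moving)
* share of the starting material used up at 10 d
* product at 10 d, in percent of the starting material charged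

Take the end state first, through the reagent ratio r, the reagent charge over the starting-material charge, which for the flask is 1.50. Ochre has r = 0.750, and its product reads 74.2% at 10.0 d, with 21.0% of the starting material unused. Grey has r = 1.10, and its starting material reads 0% at 8.00 d. So, with the other charges as in these two runs, I read r below one as a ceiling on product, at r times the starting-material charge, while above one the starting material is the limiting reagent, as in the flask.

**First rung.** At 0.500 d, grey's two readings fall short of the charge by 5.8 percentage points, so by then, as far as these readings show, a pool other than these two species has formed.

**Second rung.** Average consumption, as a share of the charge, reads 0.288 /d up to 1.25 d in ochre and 0.341 /d up to 1.67 d in grey, the run with more reagent; taking grey's later reading keeps the early pool from weighing heavily on its pace. If the pace is taken in proportion to reagent, which is my assumption, scaling grey's pace to the flask's reagent gives an estimated time scale τ, the time to use the charge at that pace, of 2.15 d.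

**Last rung.** The asked time is 4.65 times τ, so I expect the flask to reach its end state first. My reckoning gives that end state, not a yield. The forecast, on the grounds that “Early rates rise with reagent”, says all of the starting material has reacted, with conversion 100% and product 99.5% (97% to 100%).

**The result.** The flask ends thus: all of the starting material has reacted, with conversion 100% and product 98.0%.

    starting material + free catalyst → catalyst intermediate A (k = 230 /M/h)
    reagent + catalyst intermediate A ⇌ catalyst intermediate B (K = 44.0 /M, k = 130 /M/h)
    catalyst intermediate B → released group + catalyst intermediate C (k = 3.30 /h)
    catalyst intermediate C → free catalyst + product (k = 3.10 /h)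
    starting material + protic impurity → quenched substrate (k = 10.0 /M/h)

**The neighbour.** For the flask, r reckons 33.3% of the reagent charge left over, and at 10.0 d the flask holds 35% of that charge, with quenched substrate at 2.00% of the starting material charged. A neighbouring flask with 0.0075 M of reagent has r = 0.375, a ceiling of 37.5%. That neighbouring flask reads 37.5% product at 10.0 d, with reagent at 0.0443% of its charge and 58.0% of the starting material left.

All runs are calculated from invented constants, and the scatter is random.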